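- At 120 s the dusk run still shows 1.2 % of its substrate and the midnight run 0.4 %, so nearly all of each charge has reacted, and we ask how the reacted part was divided.

| flask | substrate | remark | time |
|---|---|---|---|
| dusk | 0.21 M | run made earlier |  |
| midnight | 0.57 M | run made earlier |  |
| violet | 0.15 M |  | 2.0 min |
| blue | 0.20 M |  | 2.0 min |
| amber | 0.30 M |  | 2.0 min |
| red | 0.50 M |  | 2.0 min |

| run | time / s | target / % | substrate / % |
|---|---|---|---|
| dusk | 10.0 | 19.2 | 66.6 |
| dusk | 20.0 | 30.9 | 43.7 |
| dusk | 30.0 | 39.9 | 30.4 |
| dusk | 60.0 | 52.2 | 8.4 |
| dusk | 120 | 55.6 | 1.2 |
| midnight | 10.0 | 19.9 | 65.7 |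
| midnight | 30.0 | 40.8 | 29.5 |
| midnight | 60.0 | 50.5 | 10.1 |
| midnight | 80.0 | 53.5 | 4.8 |
| midnight | 120 | 55.0 | 0.4 |

(readings scatter by 1 percentage point)

- what was read earlier has a scatter of 1 percentage point, one standard deviation
- "hardly changes" means that all values lie within two and a half points (for a concentration: within two and a half percent of the largest)

* [target] at the end for violet, blue, amber, red, in this order
* the shape of the row from first to last (rises, then falls / falls, then rises / rises all the way / falls all the way / hardly changes)

- **First instants:** by 10.0 s the dusk run has lost 33.4 % of its substrate but gained 19.2 % of target, so something we do not read takes the rest from early on.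
- **Pace:** the dusk reading at 20.0 s gives a substrate half-life of 16.7 s, and the midnight reading at 30.0 s gives 17.0 s. The midnight charge is 2.71 times the dusk charge, so the substrate behaves as first order.
- **Middle:** target gained per substrate lost is 57.5 % in dusk and 58.0 % in midnight at 10.0 s. At 60.0 s it is 57.0 % and 56.2 %, so the division barely moves with time or charge.
- **The quantity we carry:** the mean of the last readings of the two runs gives 55.7 %. This is the target share, the target formed per substrate reacted, usually called the selectivity.
- **End:** the asked 2.0 min is 7.19 half-lives, which by our reckoning leaves 0.696 % of the substrate. Target is then the share times the charge times the reacted part, so violet should hold 0.0830 M and red 0.277 M, and the row should rise.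
- **Forecast:** it gives 0.083 M, 0.111 M, 0.167 M and 0.278 M, a row that rises all the way, and it sees “no concentration effect on selectivity”. At red our figure is lower, at 0.277 M against 0.278 M.
- **Result:** the flasks give 0.0835 M, 0.111 M, 0.167 M and 0.278 M, a row that rises all the way.

    substrate → target (k = 0.0230 s⁻¹)
    substrate → side product (k = 0.0180 s⁻¹)

- In violet the step to target uses substrate 1.3 times as fast as the step to side product at the start, and the ratio is still 1.3 at 2.00 min. In red at 1.00 min, with 8.54 % of the substrate left, the target share read from the runs gives 50.9 % of the charge, and the flask holds 51.3 %. In amber at 2.00 min, with 0.730 % left, the share gives 0.166 M, and the flask holds 0.167 M.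

(The readings are calculated for substances that don't exist; scatter was added.)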